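Amounts first: you charged the capture agent at 2.00% of the substrate, so taken one for one it was worth about the margin of 2 percentage points, and I set aside your hunch that it picks the winner.

| flask | substrate | capture agent | remark | time |
|---|---|---|---|---|
| noon | 5 mM | 0.10 mM | run made earlier |  |
| dusk | 2.5 mM | 0.10 mM | run made earlier |  |
| summer | 10 mM | 0.10 mM | run made earlier |  |
| midnight | 5 mM | 0.050 mM | run made earlier |  |
| blue | 5.0 mM | 0.100 mM | one stirred flow tank at steady state, fed with the mixture as stated, mean residence time 6.0 min |  |
| amber | 5.0 mM (fed, over 6.00 min) | 0.100 mM | all but substrate at the start; substrate goes in evenly over 6.00 min, the run ends at 6.0 min | 6.0 min |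
| grey | 5.0 mM | 0.100 mM | everything together in a closed stirred flask, run for 6.0 min | 6.0 min |

| run | time / min | target / % | substrate / % |
|---|---|---|---|
| noon | 1.33 | 42.6 | 1.6 |
| noon | 2.50 | 34.7 | 0.3 |
| noon | 4.00 | 28.5 | 0 |
| noon | 5.00 | 27.5 | 0 |
| noon | 6.00 | 25.0 | 0 |
| dusk | 0.500 | 34.5 | 27.6 |
| dusk | 1.00 | 40.9 | 8.2 |
| dusk | 2.00 | 39.3 | 0 |
| dusk | 4.00 | 28.5 | 1.3 |
| dusk | 8.00 | 15.1 | 0 |
| summer | 0.500 | 34.6 | 26.4 |
| summer | 1.00 | 41.3 | 7.3 |
| summer | 2.00 | 38.8 | 2.6 |
| summer | 4.00 | 32.2 | 2.3 |
| summer | 8.00 | 19.4 | 0 |
| midnight | 0.500 | 33.9 | 25.0 |
| midnight | 1.00 | 40.1 | 5.9 |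
| midnight | 2.00 | 38.9 | 1.3 |
| midnight | 4.00 | 29.2 | 1.8 |
| midnight | 8.00 | 18.4 | 0.9 |

(scatter of a reading: 1 percentage point)

* the set-up with the highest amount of target at the outlet or at the end, in percent of the substrate put in ("none" if the first two lie within 2 percentage points) (blue / amber / grey / none)
* amount of target at the outlet or at the end, in percent of the substrate put in, blue
* amount of target at the outlet or at the end, in percent of the substrate put in, amber
* amount of target at the outlet or at the end, in percent of the substrate put in, grey

- the stated concentrations are those of everything mixed, before any reaction; amounts are the same in each set-up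
- the feed brings no volume worth counting
- the earlier runs were made in a closed, stirred flask

I looked instead for the crossing where control changes hands. The summer reading at 1.00 min put substrate loss at 2.62 min⁻¹. I read 0.114 min⁻¹ from the first and last noon readings and called it the fading rate, the fraction of target lost per minute once substrate no longer supplies it. Substrate loss was 23.0 times that, which put the peak at 1.25 min, just ahead of the first noon reading, so both readings lay past the crossing.

Running the noon line back gave 49.6% of the charge as target before any fading, and each slice of substrate then fades by its own age. Grey is the noon run again, so I took its reading of 25.0%. In amber the ages spread evenly from zero to 6.00 min, which gave me 32.7%. In blue, back-mixing divides by one plus fading rate times residence time, which gave me 26.5%. I committed to amber, ahead of blue by 6.2 points.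

The forecast differed from mine in its numbers, with blue 24.5%, amber 31%, grey 24% and best amber, and it said of amber that “Target formed later has less time to decay”.

The flask gave blue 25.8%, amber 32.3% and grey 23.5%, so amber came first.

    substrate → open intermediate (k = 0.0443 s⁻¹)
    open intermediate ⇌ target (K = 1.00, k = 0.410 s⁻¹)
    open intermediate ⇌ isomer of the product (K = 65.0, k = 0.00434 s⁻¹)
    open intermediate + capture agent → trapped intermediate (k = 13.7 L mol⁻¹ s⁻¹)
    target → over-reaction product (k = 9.23 × 10⁻⁵ s⁻¹)

The fading rate carried further: from 41.3% of target in grey read at 1.5 min, it gave 31.1% at 4.0 min, where the neighbour flask read 30.4%, and from that reading it gave 24.2% at 6.0 min. In grey, target, the kinetic product against the thermodynamic isomer of the product, faded mainly because it returned to open intermediate: with that return taken away, target in grey stood at 95.7% instead of 23.5%.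

(The data were generated by integration with constants of no real substance; the scatter is artificial.)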